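The numbers in the tables were computed with constants of no real substance.

Amounts first: each unit of starting material charged ends as target, other capture product or solvolysis product, so we reckon in fractions of that charge and ask how the captured part divides.

the same everywhere: first nucleophile 0.0525 M; second nucleophile 0.0525 M

| charge | starting material | remark | time |
|---|---|---|---|
| north-west | 0.034 M | run made earlier |  |
| north | 0.075 M | run made earlier |  |
| flask | 0.050 M |  | 2.0 d |

| run | time / d | other capture product / % | target / % |
|---|---|---|---|
| north-west | 0.125 | 18.6 | 18.5 |
| north-west | 0.333 | 36.1 | 32.3 |
| north-west | 0.625 | 46.0 | 36.6 |
| north-west | 1.04 | 47.0 | 36.0 |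
| north-west | 1.67 | 47.3 | 36.2 |
| north-west | 2.08 | 48.4 | 38.5 |
| north-west | 2.50 | 48.2 | 36.6 |
| north | 0.208 | 27.2 | 25.4 |
| north | 0.333 | 34.3 | 30.0 |
| north | 0.417 | 39.4 | 32.4 |
| north | 0.625 | 42.0 | 36.0 |
| north | 1.04 | 44.5 | 35.2 |
| north | 1.67 | 45.8 | 33.5 |
| north | 2.50 | 45.2 | 34.5 |

(each reading ± 1 percentage point)

* share of other capture product in other capture product plus target at 5.0 min
* share of other capture product in other capture product plus target at 2.0 h
* share of other capture product in other capture product plus target at 2.0 d
* which of other capture product and target there is more of at 2.0 d

- what may be going on: intermediate -> solvolysis product; starting material -> intermediate; second nucleophile + intermediate -> other capture product; first nucleophile <-> dormant form; first nucleophile -> decomposed reagent; first nucleophile + intermediate -> target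

We climb the time scales from the fastest. Intermediate and the exchange between first nucleophile and dormant form have no readings of their own, and 5.0 min and 2.0 h both precede the earliest reading, 0.125 d, so we commit to no number there. Next comes starting material: the north-west run has captured 37.1% at that reading and ends near 84.8%, which reads as a half-life of 0.151 d. Meanwhile the share of other capture product in that run climbs from 50.1% to 56.8%, so first nucleophile is falling against second nucleophile. Last, from 1.04 d both products move by about the scatter, and 2.0 d is 13.2 half-lives, so we read the flask at its end.

The end ratio is therefore what we carry. The last readings, times the charge of first nucleophile over that of second nucleophile, give 1.32 north-west and 1.31 north. Yet the north run held twice the starting material, and target took 49.3% of first nucleophile's charge there against 23.7% north-west. We call the mean 1.31 the end factor, the end ratio of other capture product to target divided by the charge ratio of second nucleophile to first, a figure read off the last readings of these runs. For the flask, with equal nucleophile charges, we reckon a share of 56.8%, with other capture product ahead.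

The forecast goes further than we do: 48.2% at 5.0 min, 49.7% at 2.0 h, 56.8% at 2.0 d, other capture product ahead, with the caution “Early values are less certain”.

The flask gives 32.2%, 51.7% and 56.0%, with 46.7% other capture product against 36.6% target; the forecast stands 16 percentage points above it at 5.0 min, and our end share 0.80 points above it at 2.0 d.

    intermediate → solvolysis product (k = 6.25 h⁻¹)
    starting material → intermediate (k = 0.204 h⁻¹)
    second nucleophile + intermediate → other capture product (k = 439 L mol⁻¹ h⁻¹)
    first nucleophile ⇌ dormant form (K = 2.00, k = 6.16 h⁻¹)
    first nucleophile → decomposed reagent (k = 0.115 h⁻¹)
    first nucleophile + intermediate → target (k = 1210 L mol⁻¹ h⁻¹)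

For the neighbour charged with 0.13 M of first nucleophile, the end factor gives a ratio of 0.530 and a share of 34.7%. That neighbour ends at 34.3%, with 59.1% target.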